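The upper flavan is built de novo and only then joined to catechin. Everything rests on assembling ring C from an α-benzyloxy aryl ketone (C2, C3, ring B) and two equivalents of a 2-fluoro-4,6-dibenzyloxybenzaldehyde (C4, ring A): an asymmetric aldol–Tishchenko reaction forms C3–C4, reduces C2 and acylates the C4 oxygen, and the freed C2 alkoxide (O1) then displaces fluoride at C8a in the same flask. The step exploits two features: C8a is meta to both ring A oxygens (C5, C7), so fluoride substitution is feasible, and C4 is the doubly activated benzylic carbon that later ionises to receive C8 of catechin anti to the C3 oxygen.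

Key step: step 3

The binaphthoxide catalyst is used as the enantiomer that delivers the (2R,3R)-aldol series drawn below.

Step 1
Reactants: 1 2,4,6-trifluorobenzaldehyde; 2 benzyl alcohol (2.05 equiv)
Product: 4 2,4-bis(benzyloxy)-6-fluorobenzaldehyde, via 4-(benzyloxy)-2,6-difluorobenzaldehyde 3 (not isolated)
Conditions: NaH (2.1 equiv), THF, 0 °C → rt
Reagents that add atoms: none
Why: Two successive SNAr (addition–elimination) displacements of fluoride by benzyloxide, first para and then ortho to the activating formyl group, should stop at 4 because the last fluorine is deactivated by two alkoxy donors; no stereocentre is formed.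

Step 2
Reactants: 5 5-bromo-1,2,3-tris(benzyloxy)benzene; 6 2-(benzyloxy)-N-methoxy-N-methylacetamide
Product: 8 2-(benzyloxy)-1-[3,4,5-tris(benzyloxy)phenyl]ethan-1-one, via aryllithium 7 (not isolated)
Conditions: n-BuLi (n-C4H9Li), THF, −78 °C; then 6, −78 → 0 °C; aq NH4Cl
Reagents that add atoms: none
Why: Bromine–lithium exchange gives aryllithium 7, which is acylated by Weinreb amide 6 through a chelated tetrahedral adduct that collapses to the ketone only on work-up, so over-addition is avoided (Weinreb ketone synthesis); no stereocentre is formed.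

Step 3
Reactants: 8 2-(benzyloxy)-1-[3,4,5-tris(benzyloxy)phenyl]ethan-1-one; 4 2,4-bis(benzyloxy)-6-fluorobenzaldehyde (2.3 equiv: one molecule is the aldol acceptor, one the hydride donor and acyl source)
Product: 11 (2R,3S,4R)-3,5,7-tris(benzyloxy)-2-[3,4,5-tris(benzyloxy)phenyl]chroman-4-yl 2,4-bis(benzyloxy)-6-fluorobenzoate, via anti-aldol adduct 9 (not isolated), via diol monoester 10 (not isolated)
Conditions: LaLi3[1,1'-binaphthalene-2,2'-diolate]3 (10 mol %, enantiomer giving the (2R,3S,4R) product), LiOSO2CF3 (30 mol %), THF, rt; then KN(SiMe3)2 (1.5 equiv), DMF, 0 → 50 °C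
Reagents that add atoms: none
Why: The lanthanum–lithium binaphthoxide turns 8 into a chelated enolate that adds reversibly to 4 (C3–C4 bond, aldol adduct 9); the aldolate adds a second molecule of 4 and the hemiacetal delivers hydride to the C2 ketone through a six-membered chair (Evans–Tishchenko step), which frees the C2 oxygen (the future O1) in 10 while masking the C4 oxygen as an aroyl ester, and KN(SiMe3)2 then makes the potassium alkoxide, which closes the pyran ring by intramolecular SNAr at the fluorine-bearing C8a. The closest known reactions are the direct catalytic asymmetric aldol–Tishchenko reaction of aryl ketones with aryl aldehydes and the alkoxide SNAr ring closure of 3,5-dialkoxyfluoroarenes used for flavan-3-ols, here run in one flask. The only ring closed is ring C, by 6-exo-trig attack of O1 on C8a (Meisenheimer adduct, loss of fluoride). C3 and C4 arise in the reversible aldol and are selected in the irreversible hydride transfer, whose chair places the C3 benzyloxy and C4 aryl groups equatorial (1,2-anti), C2 is set by the internal hydride delivery (1,3-anti to the C4 oxygen, hence syn to the C3 oxygen, which is the 2,3-cis relation of the target), and the absolute sense comes from the chiral catalyst. The step needs chemoselectivity among three oxygens and it is secured by the substrate: O3 is a benzyl ether, the C4 oxygen is acylated and could only close a four-membered ring, and any ester shift between the C2 and C4 oxygens is harmless because only the C2 alkoxide can cyclise. The C4 configuration is not critical, since C4 is ionised in step 5.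

Step 4
Reactants: 12 (+)-catechin
Product: 13 (2R,3S)-5,7-bis(benzyloxy)-2-[3,4-bis(benzyloxy)phenyl]chroman-3-ol (5,7,3',4'-tetra-O-benzylcatechin)
Conditions: BnBr (4.4 equiv), K2CO3, DMF, 0 °C → rt
Reagents that add atoms: benzyl bromide BrCc1ccccc1
Why: Williamson etherification under carbonate benzylates the four phenolic hydroxyls and spares the much less acidic secondary C3 hydroxyl; both stereocentres of the bought catechin are untouched.

Step 5
Reactants: 11 the chroman-4-yl ester from step 3; 13 5,7,3',4'-tetra-O-benzylcatechin (4 equiv)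
Product: 14 deca-O-benzyl epigallocatechin-(4β→8)-catechin: upper unit (2R,3R,4R) with benzyl ethers at O3, O5, O7 and the three ring B oxygens, lower unit (2R,3S) with benzyl ethers at O5, O7, O3', O4' and a free 3-OH
Conditions: Me3SiOSO2CF3 (0.3 equiv), CH2Cl2, −78 → −40 °C
Reagents that add atoms: none
Why: The Lewis acid ionises the C4 aroyloxy group to a flavan-4-yl cation stabilised by O1 and the C5 and C7 oxygens of ring A, and Friedel–Crafts attack of C8 of 13 (the most nucleophilic ring position, used in excess to suppress oligomers) anti to the C3 benzyloxy group should set C4 as 3,4-trans (4β), the biomimetic interflavan coupling.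

Step 6
Reactants: 14 deca-O-benzyl dimer
Product: 15 epigallocatechin-(4β→8)-catechin (target, CNP0225927.1)
Conditions: H2 (1 atm), Pd(OH)2/C, THF/MeOH/H2O, rt
Reagents that add atoms: none
Why: Catalytic hydrogenolysis cleaves all ten benzyl ethers under neutral conditions that leave the acid-labile interflavan bond and the five stereocentres intact.

Compound list
1 | 2,4,6-trifluorobenzaldehyde | O=Cc1c(F)cc(F)cc1F | starting material
2 | benzyl alcohol | OCc1ccccc1 | starting material
3 | 4-(benzyloxy)-2,6-difluorobenzaldehyde | O=Cc1c(F)cc(OCc2ccccc2)cc1F | intermediate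
4 | 2,4-bis(benzyloxy)-6-fluorobenzaldehyde | O=Cc1c(F)cc(OCc2ccccc2)cc1OCc1ccccc1 | intermediate
5 | 5-bromo-1,2,3-tris(benzyloxy)benzene | Brc1cc(OCc2ccccc2)c(OCc2ccccc2)c(OCc2ccccc2)c1 | starting material
6 | 2-(benzyloxy)-N-methoxy-N-methylacetamide | CON(C)C(=O)COCc1ccccc1 | starting material
7 | [3,4,5-tris(benzyloxy)phenyl]lithium | [Li]c1cc(OCc2ccccc2)c(OCc2ccccc2)c(OCc2ccccc2)c1 | intermediate
8 | 2-(benzyloxy)-1-[3,4,5-tris(benzyloxy)phenyl]ethan-1-one | O=C(COCc1ccccc1)c1cc(OCc2ccccc2)c(OCc2ccccc2)c(OCc2ccccc2)c1 | intermediate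
9 | (2R,3R)-2-(benzyloxy)-3-[2,4-bis(benzyloxy)-6-fluorophenyl]-3-hydroxy-1-[3,4,5-tris(benzyloxy)phenyl]propan-1-one (anti-aldol adduct) | O=C(c1cc(OCc2ccccc2)c(OCc2ccccc2)c(OCc2ccccc2)c1)[C@H](OCc1ccccc1)[C@@H](c1c(F)cc(OCc2ccccc2)cc1OCc1ccccc1)O | intermediate
10 | (1R,2S,3R)-2-(benzyloxy)-1-[2,4-bis(benzyloxy)-6-fluorophenyl]-3-hydroxy-3-[3,4,5-tris(benzyloxy)phenyl]propyl 2,4-bis(benzyloxy)-6-fluorobenzoate (anti,anti diol monoester) | O[C@H](c1cc(OCc2ccccc2)c(OCc2ccccc2)c(OCc2ccccc2)c1)[C@H](OCc1ccccc1)[C@@H](c1c(F)cc(OCc2ccccc2)cc1OCc1ccccc1)OC(=O)c1c(F)cc(OCc2ccccc2)cc1OCc1ccccc1 | intermediate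
11 | (2R,3S,4R)-3,5,7-tris(benzyloxy)-2-[3,4,5-tris(benzyloxy)phenyl]chroman-4-yl 2,4-bis(benzyloxy)-6-fluorobenzoate (2,3-cis, 3,4-cis) | O(Cc1ccccc1)c1cc(OCc3ccccc3)c2c(c1)O[C@H](c1cc(OCc3ccccc3)c(OCc3ccccc3)c(OCc3ccccc3)c1)[C@H](OCc1ccccc1)[C@@H]2OC(=O)c1c(F)cc(OCc2ccccc2)cc1OCc1ccccc1 | intermediate
12 | (+)-catechin, (2R,3S) | Oc1cc(O)c2c(c1)O[C@H](c1ccc(O)c(O)c1)[C@@H](O)C2 | starting material
13 | (2R,3S)-5,7-bis(benzyloxy)-2-[3,4-bis(benzyloxy)phenyl]chroman-3-ol | O(Cc1ccccc1)c1cc(OCc2ccccc2)c2c(c1)O[C@H](c1ccc(OCc3ccccc3)c(OCc3ccccc3)c1)[C@@H](O)C2 | intermediate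
14 | deca-O-benzyl epigallocatechin-(4β→8)-catechin, upper unit (2R,3R,4R), lower unit (2R,3S), lower 3-OH free | O(Cc1ccccc1)c1cc(OCc3ccccc3)c2c(c1)O[C@H](c1cc(OCc3ccccc3)c(OCc3ccccc3)c(OCc3ccccc3)c1)[C@H](OCc1ccccc1)[C@H]2c1c(OCc2ccccc2)cc(OCc2ccccc2)c2c1O[C@H](c1ccc(OCc3ccccc3)c(OCc3ccccc3)c1)[C@@H](O)C2 | intermediate
15 | epigallocatechin-(4β→8)-catechin, upper unit (2R,3R,4R), lower unit (2R,3S) | Oc1cc(O)c2c(c1)O[C@H](c1cc(O)c(O)c(O)c1)[C@H](O)[C@H]2c1c(O)cc(O)c2c1O[C@H](c1ccc(O)c(O)c1)[C@@H](O)C2 | target

Total step count: 6. Longest linear sequence: 4 steps (step 1 or 2, then steps 3, 5 and 6).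

Steps most likely to fail

Step 3 (key step). The process at risk is the hydride transfer: the doubly ortho-substituted, electron-rich aldehyde may form the hemiacetal slowly, so that the reversible aldol stalls or catalyst control over enantio- and diastereoselection erodes. The fallback gives up catalyst control and resolves through the chiral lower unit. It sets out from 8 and 4 and uses the stoichiometric lithium enolate (LiN(SiMe3)2, THF, −78 → 0 °C; then KN(SiMe3)2, DMF), a known aldol–Tishchenko variant driven by a full equivalent of alkoxide. This should give 9, 10 and 11 as racemates, that is together with the enantiomeric aldol adduct F1, the enantiomeric diol monoester F2 and the enantiomeric chroman ester F3. Coupling of the racemic ester with 13 under the conditions of step 5 should then give 14 together with the diastereomeric dimer F4, which is removed by chromatography; the route is rejoined at 14.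

Step 5. The process at risk is selective capture of the cation: slow ionisation of the hindered all-cis ester, attack through C6 of 13, or attack of the product on a second cation (oligomerisation). The fallback changes the mode of activation from a hard Lewis acid to a thiophile. It sets out from 11, which with benzyl mercaptan and BF3·OEt2 (CH2Cl2, −78 °C) should give the 4β-benzylthio flavan F5. AgBF4 in THF at 0 °C then releases the cation slowly in the presence of 13 and should give 14, where the route is rejoined.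

Step 1. The process at risk is regio- and chemocontrol: substitution of both ortho fluorines, a third substitution, or benzyloxide addition to the formyl group. The fallback installs the formyl group last. It sets out from 2, which with 1,3,5-trifluorobenzene (NaH, DMF, 80 °C) should give 1,3-bis(benzyloxy)-5-fluorobenzene F6. Vilsmeier–Haack formylation (POCl3, DMF; then aq NaOAc) at the position between fluorine and one benzyloxy group, para to the other, should give 4, where the route is rejoined.

Further compounds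
F1 | step 3 | (2S,3S)-2-(benzyloxy)-3-[2,4-bis(benzyloxy)-6-fluorophenyl]-3-hydroxy-1-[3,4,5-tris(benzyloxy)phenyl]propan-1-one | O=C(c1cc(OCc2ccccc2)c(OCc2ccccc2)c(OCc2ccccc2)c1)[C@@H](OCc1ccccc1)[C@H](c1c(F)cc(OCc2ccccc2)cc1OCc1ccccc1)O
F2 | step 3 | (1S,2R,3S)-2-(benzyloxy)-1-[2,4-bis(benzyloxy)-6-fluorophenyl]-3-hydroxy-3-[3,4,5-tris(benzyloxy)phenyl]propyl 2,4-bis(benzyloxy)-6-fluorobenzoate | O[C@@H](c1cc(OCc2ccccc2)c(OCc2ccccc2)c(OCc2ccccc2)c1)[C@@H](OCc1ccccc1)[C@H](c1c(F)cc(OCc2ccccc2)cc1OCc1ccccc1)OC(=O)c1c(F)cc(OCc2ccccc2)cc1OCc1ccccc1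
F3 | step 3 | (2S,3R,4S)-3,5,7-tris(benzyloxy)-2-[3,4,5-tris(benzyloxy)phenyl]chroman-4-yl 2,4-bis(benzyloxy)-6-fluorobenzoate | O(Cc1ccccc1)c1cc(OCc3ccccc3)c2c(c1)O[C@@H](c1cc(OCc3ccccc3)c(OCc3ccccc3)c(OCc3ccccc3)c1)[C@@H](OCc1ccccc1)[C@H]2OC(=O)c1c(F)cc(OCc2ccccc2)cc1OCc1ccccc1
F4 | step 3 | deca-O-benzyl dimer with (2S,3S,4S) upper unit and (2R,3S) lower unit, diastereomer of 14 | O(Cc1ccccc1)c1cc(OCc3ccccc3)c2c(c1)O[C@@H](c1cc(OCc3ccccc3)c(OCc3ccccc3)c(OCc3ccccc3)c1)[C@@H](OCc1ccccc1)[C@@H]2c1c(OCc2ccccc2)cc(OCc2ccccc2)c2c1O[C@H](c1ccc(OCc3ccccc3)c(OCc3ccccc3)c1)[C@@H](O)C2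
F5 | step 5 | (2R,3S,4S)-4-(benzylsulfanyl)-3,5,7-tris(benzyloxy)-2-[3,4,5-tris(benzyloxy)phenyl]chroman (2,3-cis, 3,4-trans) | O(Cc1ccccc1)c1cc(OCc3ccccc3)c2c(c1)O[C@H](c1cc(OCc3ccccc3)c(OCc3ccccc3)c(OCc3ccccc3)c1)[C@H](OCc1ccccc1)[C@H]2SCc1ccccc1
F6 | step 1 | 1,3-bis(benzyloxy)-5-fluorobenzene | Fc1cc(OCc2ccccc2)cc(OCc2ccccc2)c1
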